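**Assumption.** The target is taken as drawn, as the free hydrogen sulfate. Its potassium salt 16 is the form that is handled, and the acid is liberated only in the last operation.

## Analysis of the target

The target is a flavonol: a 4H-chromen-4-one (benzo ring A fused to pyranone ring C) with a 4-hydroxyphenyl ring B at C2, hydroxyls at C5, C6 and C7, hydrogen at C8, and a hydrogen sulfate ester on the oxygen at C3. It has no stereocentre, so the whole problem is regiochemistry among six oxygen atoms. The enol-type sulfate monoester at O3 is cleaved by protic and Lewis acids, fastest in its free-acid form, and the contiguous 5,6,7-triol is a pyrogallol-type unit that air oxidises in base. Two things make the synthesis hard. The sulfate must go on O3 alone in the presence of four phenols, and ring A needs oxygen at C6, whereas oxidation of cheap 5,7-dioxygenated flavones goes para to O5, at C8. The strategy rests on the near-symmetry of ring A about C4a: C5 and C8a both carry oxygen ortho to C4a, so breaking O1–C2 and reclosing through the oxygen on C5 turns a 5,7,8-trioxygenated flavone into the 5,6,7 isomer, with the former C8 oxygen ending at C6. A second handle is C3–H, the only vinylic hydrogen next to the C4 carbonyl; it can be exchanged for hydroxyl after all phenols are benzylated, so that O3 is the single free hydroxyl when the sulfate is placed.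

## Retrosynthetic reasoning

**17 to 15.** The last bonds handled are the four aryl O–benzyl bonds, not the O3–S bond. The sulfate cannot survive acidic deprotection, so the phenols are masked by groups that leave under neutral reductive conditions. Hydrogenolysis of 15 should leave the sulfate untouched as its potassium salt 16, and one equivalent of acid then gives 17.

**15 to 13.** Cutting O3–S leads to flavonol 13, in which O3 is the only free hydroxyl, so sulfation needs no regiocontrol. The first-formed pyridinium salt 14 is exchanged to the potassium salt 15 so that no amine interferes with the hydrogenolysis.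

**13 to 10.** The C3–O bond is cut next. In 10, C3–H is the only C–H that a hindered amide base removes; the vinyl anion 11 is trapped as borate 12 and oxidised. Placing this step late keeps C3 unsubstituted while ring A is rearranged, which matters because the ring opening on which the isomerisation depends is expected to be far less ready once C3 carries oxygen.

**10 to 9 and 2.** Four O–benzyl bonds are cut. All four phenols of 9 are capped in one operation with 2, which both protects the oxidisable triol and removes every acidic O–H before the lithiation.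

**9 to 7 (strategic).** The O1–C2 bond of 9 is cut and traced back to the isomeric O1–C2 bond of 7 through the open-chain diketone 8. No carbon–carbon bond is made; a ring A pattern that is hard to install directly (oxygen at C6) is exchanged for one that is easy (oxygen at C8). The forward reaction has to open ring C reversibly and let the more stable closure accumulate.

**7 to 6.** Two O–benzyl bonds are cut. The benzyl groups are removed by hydrogenolysis before the acid step rather than in it, because benzyl cations set free in hot acid would alkylate the electron-rich ring A.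

**6 to 3 and 4.** The C8–O bond is cut. With the 7- and 4'-hydroxyls blocked, the 5-hydroxyl of 3 is the only phenol, and persulfate 4 oxidises its free para position, C8, through aryl sulfate 5.

**3 to 1 and 2.** Two O–benzyl bonds are cut. The chelated 5-hydroxyl of 1 is much less reactive than the 7- and 4'-hydroxyls, so selective dibenzylation of this cheap natural flavone needs no extra control.

## Alternatives that were turned down

**Alternative 1:** The C3–C4 bond is disconnected with inverted polarity at C4. In the forward step a thiazolium-derived carbene would add to the aryl aldehyde of 2,3,4-tris(benzyloxy)-6-{1-[4-(benzyloxy)phenyl]-2-oxoethoxy}benzaldehyde A2, and the resulting acyl-anion equivalent would attack the aliphatic aldehyde to close ring C as 5,6,7-tris(benzyloxy)-2-[4-(benzyloxy)phenyl]-3-hydroxychroman-4-one A1.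
- For it: the C3 oxygen arrives with the ring, so no strong-base C3 functionalisation is needed; the conditions are mild and metal-free; the two stereocentres of A1 do not matter, since dehydrogenation to 13 removes both. On mildness of the C3 oxygenation it is stronger than the chosen plan.
- Against it: the carbene must choose the hindered, electron-rich, doubly ortho-substituted aryl aldehyde over the unhindered aliphatic one, which is the mismatched polarity. Reversal of donor and acceptor roles would give the wrong acyloin.
- Against it: A2 contains an α-aryl-α-aryloxy aldehyde whose C–H is doubly activated, so enolisation, aldol reaction and loss of phenoxide compete.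
- Against it: A2 needs a fully built pentasubstituted ring A aldehyde plus an O-alkylation of a hindered phenol, and A1 needs a further oxidation. The sequence would be longer than eight steps, with the risk spread over several of them.
- The chosen route makes no carbon–carbon bond and keeps the uncertainty in one thermodynamically driven step.

**Alternative 2:** Ring A is disconnected at C7–C8 and C5–C6. In the forward step the lateral carbanion of methyl 6-[4-(benzyloxy)phenyl]-5-(methoxymethoxy)-2-methyl-4-oxo-4H-pyran-3-carboxylate A4 would be acylated by methyl (benzyloxy)acetate A5, and the new ketone would close onto the ring ester to give 6-(benzyloxy)-2-[4-(benzyloxy)phenyl]-5,7-dihydroxy-3-(methoxymethoxy)-4H-chromen-4-one A3.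
- For it: all ring A oxygens and the C3 oxygen are in place in one step, and O6 and O3 are already differentiated from O5 and O7. On oxygen differentiation it is stronger than the chosen plan.
- Against it: the closure must come from the α-alkoxy carbon (future C6), but the first site deprotonated in the acylated intermediate is the doubly activated methylene (future C8), so a dianion or an unfavourable equilibrium is required.
- Against it: 2-methyl-4-pyranones are prone to nucleophilic ring opening under the bases that lateral metalation needs, and A5 self-condenses.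
- Against it: A4 is itself a multistep target, and from A3 it still takes benzylation, acetal removal, sulfation and hydrogenolysis to finish by way of 13.
- The chosen route starts from the intact flavone skeleton and needs no annulation that lacks a close model.

**Alternative 3:** Ring C is disconnected at C4a–C4, C4–C3 and O1–C2. In the forward step zerovalent palladium would insert into the carbon–iodine bond of 2-iodo-3,4,5-tris(benzyloxy)phenol A7, take up carbon monoxide A9 and 1-(benzyloxy)-4-ethynylbenzene A8, and the phenol oxygen would close onto C2 (6-endo-dig) to give 5,6,7-tris(benzyloxy)-2-[4-(benzyloxy)phenyl]-4H-chromen-4-one A6. The product A6 is the same compound as 10.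
- For it: it is convergent, the reaction type is well established for 2-iodophenols, and it reaches 10 without handling free, air-sensitive polyphenols or hot mineral acid. On convergence and mildness it is the stronger plan, and its step count to 10 is similar.
- Against it: the iodide of A7 sits between a hydroxyl and a benzyloxy group on a very electron-rich ring, so oxidative addition and the insertion of carbon monoxide A9 are slow. Direct coupling of A8 without carbonylation, and 5-exo-dig closure to an aurone, are the expected competitors.
- Against it: A7 and A8 must each be made, and the toxic gas A9 is used under pressure.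
- The chosen route offers a cheap natural flavone as the only skeletal building block, no transition-metal carbon–carbon coupling, and regioconvergence: oxygenation at C8 or at C6 both end in 9.

Key step: step 4

## Route

**Step 1**
Reactants: 1 apigenin; 2 benzyl bromide
Product: 3 apigenin 7,4'-dibenzyl ether (7-(benzyloxy)-2-[4-(benzyloxy)phenyl]-5-hydroxy-4H-chromen-4-one)
Conditions: BnBr (2.2 equiv), K2CO3, DMF, rt
Reagents that add atoms: benzyl bromide 2, BrCc1ccccc1
Why: Williamson etherification; the 7- and 4'-hydroxyls are the acidic, unhindered phenols, whereas the 5-hydroxyl is held in a hydrogen bond to the C4 carbonyl and should not be alkylated by carbonate at room temperature.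

**Step 2**
Reactants: 3 apigenin 7,4'-dibenzyl ether; 4 potassium peroxydisulfate
Product: 6 isoscutellarein 7,4'-dibenzyl ether (7-(benzyloxy)-2-[4-(benzyloxy)phenyl]-5,8-dihydroxy-4H-chromen-4-one), via potassium 8-sulfate 5 (not isolated)
Conditions: K2S2O8 (1.2 equiv), aq. KOH, pyridine, 10–20 °C; pH 4, recovery of unreacted 3; then 2 M HCl, Na2SO3, 80 °C
Reagents that add atoms: potassium peroxydisulfate 4, [K+].[K+].[O-]S(=O)(=O)OOS(=O)(=O)[O-]
Why: Elbs persulfate oxidation; the 5-phenolate, the only phenolate present, attacks the peroxide oxygen through C8, its only free para position, to give aryl sulfate 5, and acid hydrolysis with S–O cleavage frees the phenol. Minor attack at C6 would be harmless, because that isomer also ends in 9 after steps 3 and 4.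

**Step 3**
Reactants: 6 isoscutellarein 7,4'-dibenzyl ether
Product: 7 isoscutellarein (5,7,8-trihydroxy-2-(4-hydroxyphenyl)-4H-chromen-4-one)
Conditions: H2 (1 atm), 10% Pd/C, THF–MeOH, rt; work-up under Ar
Reagents that add atoms: none
Why: Hydrogenolysis of aryl benzyl ethers over Pd/C; the conjugated C2–C3 double bond of the pyranone should not be reduced at atmospheric pressure, and no acid is present that could release benzyl cations onto ring A.

**Step 4**
Reactants: 7 isoscutellarein
Product: 9 scutellarein (5,6,7-trihydroxy-2-(4-hydroxyphenyl)-4H-chromen-4-one), via ring-opened 1,3-diketone 8 (not isolated)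
Conditions: 48% aq. HBr, AcOH, reflux (about 120 °C), Ar
Reagents that add atoms: water, O (taken up on ring opening to 8 and released again on reclosure; no atom of it remains in 9)
Why: This is the Wessely–Moser rearrangement of a 5,7,8-trihydroxyflavone. Protonation of the C4 carbonyl of 7 makes ring C a 4-hydroxybenzopyrylium ion; water adds at C2 and the O1–C2 bond breaks to give diketone 8, in which the old O1 is a free phenol. After rotation about the aryl–carbonyl bond, the other ortho hydroxyl (the former 5-hydroxyl) adds to the protonated C2 carbonyl in a 6-exo-trig closure, and loss of water restores the pyranone with a new O1–C2 bond. The old O1 is now the chelated 5-hydroxyl and the old C8 oxygen sits at C6. No stereocentre is formed. The step needs 9 and not 7: both closures of 8 are reversible in hot mineral acid, so the outcome is thermodynamic, and for flavones the 5,6,7 pattern is the established sink (a hydrogen-bond relay from the 7- through the 6- and 5-hydroxyl to the C4 carbonyl, and no hydroxyl next to O1). Ring B and its hydroxyl are spectators. Argon and a limited reflux time keep oxidation of the polyphenols and acid cleavage of 8 in check.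

**Step 5**
Reactants: 9 scutellarein; 2 benzyl bromide
Product: 10 scutellarein tetrabenzyl ether (5,6,7-tris(benzyloxy)-2-[4-(benzyloxy)phenyl]-4H-chromen-4-one)
Conditions: BnBr (6 equiv), K2CO3, KI (cat.), DMF, 70 °C, Ar
Reagents that add atoms: benzyl bromide 2, BrCc1ccccc1
Why: Williamson etherification under forcing conditions; excess halide, iodide catalysis and heat are there for the chelated 5-hydroxyl, and air is excluded because the triol phenolate is easily oxidised.

**Step 6**
Reactants: 10 scutellarein tetrabenzyl ether
Product: 13 5,6,7-tris(benzyloxy)-2-[4-(benzyloxy)phenyl]-3-hydroxy-4H-chromen-4-one, via 3-lithioflavone 11 (not isolated), via lithium trimethoxyborate 12 (not isolated)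
Conditions: LiN(iPr)2 (1.3 equiv), THF, −78 °C; B(OMe)3, −78 to 0 °C; AcOH, 30% H2O2, 0 °C to rt
Reagents that add atoms: lithium diisopropylamide, [Li]N(C(C)C)C(C)C (Li in 11); trimethyl borate, COB(OC)OC (B(OMe)3 in 12); hydrogen peroxide, OO (O at C3 in 13)
Why: C3 lithiation of a flavone followed by borylation and oxidation; the hindered amide removes C3–H, the vinylic hydrogen next to the carbonyl, the vinyl anion 11 is trapped as borate 12, and peroxide-induced migration of C3 from boron to oxygen gives the flavonol. Keeping 11 at −78 °C until the borate quench guards against ring opening by loss of the O1 phenoxide.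

**Step 7**
Reactants: 13 5,6,7-tris(benzyloxy)-2-[4-(benzyloxy)phenyl]-3-hydroxy-4H-chromen-4-one
Product: 15 potassium 5,6,7-tris(benzyloxy)-2-[4-(benzyloxy)phenyl]-4-oxo-4H-chromen-3-yl sulfate, via pyridinium 3-sulfate 14 (not isolated)
Conditions: SO3·pyridine (5 equiv), pyridine, 50 °C; then KOH, MeOH, 0 °C (to pH 8)
Reagents that add atoms: sulfur trioxide–pyridine complex, [O-]S(=O)(=O)[n+]1ccccc1 (SO3 in 14 and 15, pyridine in 14); potassium hydroxide, [K+].[OH-] (K in 15)
Why: O-sulfation of an enolic hydroxyl by the sulfur trioxide–amine adduct; O3 is the only free hydroxyl, so no regiocontrol is needed. Exchange to the potassium salt removes pyridine, which would slow the hydrogenolysis that follows.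

**Step 8**
Reactants: 15 potassium 5,6,7-tris(benzyloxy)-2-[4-(benzyloxy)phenyl]-4-oxo-4H-chromen-3-yl sulfate
Product: 17 5,6,7-trihydroxy-2-(4-hydroxyphenyl)-4-oxo-4H-chromen-3-yl hydrogen sulfate (target), via potassium salt 16 (not isolated)
Conditions: H2 (1 atm), 10% Pd/C, THF–MeOH–H2O, rt; then 0.1 M HCl (1.0 equiv), 0 °C, C18 desalting, freeze-drying
Reagents that add atoms: none
Why: Hydrogenolysis of the four benzyl ethers over Pd/C; the sulfate monoester anion is inert to hydrogen and should not poison the catalyst. One equivalent of acid in the cold with immediate desalting should give the hydrogen sulfate without exposing it to excess acid.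

## Compound list

1 | apigenin (5,7-dihydroxy-2-(4-hydroxyphenyl)-4H-chromen-4-one) | O=c1cc(-c2ccc(O)cc2)oc2cc(O)cc(O)c12 | starting material
2 | benzyl bromide | BrCc1ccccc1 | starting material
3 | apigenin 7,4'-dibenzyl ether (7-(benzyloxy)-2-[4-(benzyloxy)phenyl]-5-hydroxy-4H-chromen-4-one) | O=c1cc(-c2ccc(OCc3ccccc3)cc2)oc2cc(OCc3ccccc3)cc(O)c12 | intermediate
4 | potassium peroxydisulfate | [K+].[K+].[O-]S(=O)(=O)OOS(=O)(=O)[O-] | starting material
5 | potassium 7-(benzyloxy)-2-[4-(benzyloxy)phenyl]-5-hydroxy-4-oxo-4H-chromen-8-yl sulfate | O=c1cc(-c2ccc(OCc3ccccc3)cc2)oc2c(OS(=O)(=O)[O-])c(OCc3ccccc3)cc(O)c12.[K+] | intermediate (not isolated)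
6 | isoscutellarein 7,4'-dibenzyl ether (7-(benzyloxy)-2-[4-(benzyloxy)phenyl]-5,8-dihydroxy-4H-chromen-4-one) | O=c1cc(-c2ccc(OCc3ccccc3)cc2)oc2c(O)c(OCc3ccccc3)cc(O)c12 | intermediate
7 | isoscutellarein (5,7,8-trihydroxy-2-(4-hydroxyphenyl)-4H-chromen-4-one) | O=c1cc(-c2ccc(O)cc2)oc2c(O)c(O)cc(O)c12 | intermediate
8 | 1-(4-hydroxyphenyl)-3-(2,3,4,6-tetrahydroxyphenyl)propane-1,3-dione | O=C(CC(=O)c1ccc(O)cc1)c1c(O)cc(O)c(O)c1O | intermediate (not isolated)
9 | scutellarein (5,6,7-trihydroxy-2-(4-hydroxyphenyl)-4H-chromen-4-one) | O=c1cc(-c2ccc(O)cc2)oc2cc(O)c(O)c(O)c12 | intermediate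
10 | scutellarein tetrabenzyl ether (5,6,7-tris(benzyloxy)-2-[4-(benzyloxy)phenyl]-4H-chromen-4-one) | O=c1cc(-c2ccc(OCc3ccccc3)cc2)oc2cc(OCc3ccccc3)c(OCc3ccccc3)c(OCc3ccccc3)c12 | intermediate
11 | 5,6,7-tris(benzyloxy)-2-[4-(benzyloxy)phenyl]-3-lithio-4H-chromen-4-one | [Li]c1c(-c2ccc(OCc3ccccc3)cc2)oc2cc(OCc3ccccc3)c(OCc3ccccc3)c(OCc3ccccc3)c2c1=O | intermediate (not isolated)
12 | lithium trimethoxy{5,6,7-tris(benzyloxy)-2-[4-(benzyloxy)phenyl]-4-oxo-4H-chromen-3-yl}borate | [Li+].CO[B-](OC)(OC)c1c(-c2ccc(OCc3ccccc3)cc2)oc2cc(OCc3ccccc3)c(OCc3ccccc3)c(OCc3ccccc3)c2c1=O | intermediate (not isolated)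
13 | 5,6,7-tris(benzyloxy)-2-[4-(benzyloxy)phenyl]-3-hydroxy-4H-chromen-4-one | O=c1c(O)c(-c2ccc(OCc3ccccc3)cc2)oc2cc(OCc3ccccc3)c(OCc3ccccc3)c(OCc3ccccc3)c12 | intermediate
14 | pyridinium 5,6,7-tris(benzyloxy)-2-[4-(benzyloxy)phenyl]-4-oxo-4H-chromen-3-yl sulfate | O=c1c(OS(=O)(=O)[O-])c(-c2ccc(OCc3ccccc3)cc2)oc2cc(OCc3ccccc3)c(OCc3ccccc3)c(OCc3ccccc3)c12.c1cc[nH+]cc1 | intermediate (not isolated)
15 | potassium 5,6,7-tris(benzyloxy)-2-[4-(benzyloxy)phenyl]-4-oxo-4H-chromen-3-yl sulfate | O=c1c(OS(=O)(=O)[O-])c(-c2ccc(OCc3ccccc3)cc2)oc2cc(OCc3ccccc3)c(OCc3ccccc3)c(OCc3ccccc3)c12.[K+] | intermediate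
16 | potassium 5,6,7-trihydroxy-2-(4-hydroxyphenyl)-4-oxo-4H-chromen-3-yl sulfate | O=c1c(OS(=O)(=O)[O-])c(-c2ccc(O)cc2)oc2cc(O)c(O)c(O)c12.[K+] | intermediate (not isolated)
17 | 5,6,7-trihydroxy-2-(4-hydroxyphenyl)-4-oxo-4H-chromen-3-yl hydrogen sulfate | O=c1c(OS(=O)(=O)O)c(-c2ccc(O)cc2)oc2cc(O)c(O)c(O)c12 | target

## Step count and least certain steps

Total step count: 8. Longest linear sequence: 8 steps, from 1 to 17.

**Step 4 (key step).** The most likely failure is incomplete equilibration, leaving the two isomers as a mixture that is hard to separate. Beside it stand irreversible acid cleavage of the open-chain diketone, air oxidation of the polyphenols, and ring bromination by traces of bromine formed from HBr. Fallback: the oxygen is put at C6 directly and the isomerisation is bypassed. Setting out from 3, iodination with benzyltrimethylammonium dichloroiodate and CaCO3 in CH2Cl2–MeOH should go ortho to the free, chelated 5-hydroxyl to give 7-(benzyloxy)-2-[4-(benzyloxy)phenyl]-5-hydroxy-6-iodo-4H-chromen-4-one F1. Benzylation of the 5-hydroxyl (BnBr, K2CO3, DMF, 70 °C) gives 5,7-bis(benzyloxy)-2-[4-(benzyloxy)phenyl]-6-iodo-4H-chromen-4-one F2. Ullmann-type C–O coupling with benzyl alcohol (CuI, 3,4,7,8-tetramethyl-1,10-phenanthroline, Cs2CO3, toluene, 110 °C) comes back to the route at 10.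

**Step 2.** Persulfate is partly consumed by radical decomposition, so conversion is expected to be modest, with recovery of 3. Over-oxidation to the 5,8-quinone and partial loss of benzyl groups during the hot acid hydrolysis are the other concerns. Fallback: halogenation and C–O coupling in place of the oxidation. Setting out from 3, benzylation of the 5-hydroxyl gives 5,7-bis(benzyloxy)-2-[4-(benzyloxy)phenyl]-4H-chromen-4-one F3. With the 5-oxygen alkylated, electrophilic iodination (N-iodosuccinimide, CF3CO2H cat., MeCN) should go to C8, para to the 5-benzyloxy group and less hindered than C6, giving 5,7-bis(benzyloxy)-2-[4-(benzyloxy)phenyl]-8-iodo-4H-chromen-4-one F4. Copper-catalysed coupling with benzyl alcohol as above gives 5,7,8-tris(benzyloxy)-2-[4-(benzyloxy)phenyl]-4H-chromen-4-one F5, and hydrogenolysis (H2, Pd/C) comes back at 7.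

**Step 6.** The lithiated pyranone can open by β-elimination of the O1 phenoxide if it warms before the borate quench. Incomplete deprotonation and protodeboronation before the oxidation would return 10. Fallback: epoxidation instead of metalation. Setting out from 10, dimethyldioxirane in acetone–CH2Cl2 at 0 °C should give the racemic, cis-fused 2,3-epoxide 4,5,6-tris(benzyloxy)-1a-[4-(benzyloxy)phenyl]-1a,7a-dihydro-7H-oxireno[2,3-b]chromen-7-one F6. Acid-catalysed opening and tautomerisation (TsOH cat., CH2Cl2) comes back at 13.

**Step 5.** The triol phenolate may be oxidised to an ortho-quinone before it is alkylated, alkylation may stall before the chelated 5-hydroxyl reacts, and C-benzylation at C8 is possible. Fallback: the phenolates are released slowly from esters. Setting out from 9, acetylation (Ac2O, pyridine) gives 5,6,7-triacetoxy-2-(4-acetoxyphenyl)-4H-chromen-4-one F7. Deacetylative benzylation (BnBr, K2CO3, KI, moist acetone, reflux), in which each phenolate is alkylated as it is uncovered, comes back at 10.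

**Step 7.** Sulfation of the hindered, hydrogen-bonded 3-hydroxyl between the C2 aryl group and the C4 carbonyl may be sluggish, and the polar salt may be lost on purification. The free acid may also lose the sulfate during protonation in step 8. Fallback: the sulfate is introduced as a neutral, chromatographable diester, which replaces steps 7 and 8. Setting out from 13, 2,2,2-trichloroethyl chlorosulfate with Et3N and 4-(dimethylamino)pyridine in THF gives 5,6,7-tris(benzyloxy)-2-[4-(benzyloxy)phenyl]-4-oxo-4H-chromen-3-yl 2,2,2-trichloroethyl sulfate F8. Transfer hydrogenolysis (Pd/C, HCO2NH4, MeOH–THF) removes the trichloroethyl group and the four benzyl groups in one operation to give ammonium 5,6,7-trihydroxy-2-(4-hydroxyphenyl)-4-oxo-4H-chromen-3-yl sulfate F9. One equivalent of cold dilute HCl and C18 desalting comes back at 17.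

## Further compounds

F1 | step 4 | 7-(benzyloxy)-2-[4-(benzyloxy)phenyl]-5-hydroxy-6-iodo-4H-chromen-4-one | O=c1cc(-c2ccc(OCc3ccccc3)cc2)oc2cc(OCc3ccccc3)c(I)c(O)c12
F2 | step 4 | 5,7-bis(benzyloxy)-2-[4-(benzyloxy)phenyl]-6-iodo-4H-chromen-4-one | O=c1cc(-c2ccc(OCc3ccccc3)cc2)oc2cc(OCc3ccccc3)c(I)c(OCc3ccccc3)c12
F3 | step 2 | 5,7-bis(benzyloxy)-2-[4-(benzyloxy)phenyl]-4H-chromen-4-one | O=c1cc(-c2ccc(OCc3ccccc3)cc2)oc2cc(OCc3ccccc3)cc(OCc3ccccc3)c12
F4 | step 2 | 5,7-bis(benzyloxy)-2-[4-(benzyloxy)phenyl]-8-iodo-4H-chromen-4-one | O=c1cc(-c2ccc(OCc3ccccc3)cc2)oc2c(I)c(OCc3ccccc3)cc(OCc3ccccc3)c12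
F5 | step 2 | 5,7,8-tris(benzyloxy)-2-[4-(benzyloxy)phenyl]-4H-chromen-4-one | O=c1cc(-c2ccc(OCc3ccccc3)cc2)oc2c(OCc3ccccc3)c(OCc3ccccc3)cc(OCc3ccccc3)c12
F6 | step 6 | 4,5,6-tris(benzyloxy)-1a-[4-(benzyloxy)phenyl]-1a,7a-dihydro-7H-oxireno[2,3-b]chromen-7-one (racemic, cis-fused epoxide) | O=C1C2OC2(c2ccc(OCc3ccccc3)cc2)Oc2cc(OCc3ccccc3)c(OCc3ccccc3)c(OCc3ccccc3)c21
F7 | step 5 | 5,6,7-triacetoxy-2-(4-acetoxyphenyl)-4H-chromen-4-one | CC(=O)Oc1ccc(-c2cc(=O)c3c(OC(C)=O)c(OC(C)=O)c(OC(C)=O)cc3o2)cc1
F8 | step 7 | 5,6,7-tris(benzyloxy)-2-[4-(benzyloxy)phenyl]-4-oxo-4H-chromen-3-yl 2,2,2-trichloroethyl sulfate | O=c1c(OS(=O)(=O)OCC(Cl)(Cl)Cl)c(-c2ccc(OCc3ccccc3)cc2)oc2cc(OCc3ccccc3)c(OCc3ccccc3)c(OCc3ccccc3)c12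
F9 | step 7 | ammonium 5,6,7-trihydroxy-2-(4-hydroxyphenyl)-4-oxo-4H-chromen-3-yl sulfate | [NH4+].[O-]S(=O)(=O)Oc1c(-c2ccc(O)cc2)oc2cc(O)c(O)c(O)c2c1=O
A1 | alternative 1 | 5,6,7-tris(benzyloxy)-2-[4-(benzyloxy)phenyl]-3-hydroxychroman-4-one (racemic, both diastereomers) | O=C1c2c(OCc3ccccc3)c(OCc3ccccc3)c(OCc3ccccc3)cc2OC(c2ccc(OCc3ccccc3)cc2)C1O
A2 | alternative 1 | 2,3,4-tris(benzyloxy)-6-{1-[4-(benzyloxy)phenyl]-2-oxoethoxy}benzaldehyde (racemic) | O=CC(Oc1cc(OCc2ccccc2)c(OCc2ccccc2)c(OCc2ccccc2)c1C=O)c1ccc(OCc2ccccc2)cc1
A3 | alternative 2 | 6-(benzyloxy)-2-[4-(benzyloxy)phenyl]-5,7-dihydroxy-3-(methoxymethoxy)-4H-chromen-4-one | COCOc1c(-c2ccc(OCc3ccccc3)cc2)oc2cc(O)c(OCc3ccccc3)c(O)c2c1=O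
A4 | alternative 2 | methyl 6-[4-(benzyloxy)phenyl]-5-(methoxymethoxy)-2-methyl-4-oxo-4H-pyran-3-carboxylate | COC(=O)c1c(C)oc(-c2ccc(OCc3ccccc3)cc2)c(OCOC)c1=O
A5 | alternative 2 | methyl (benzyloxy)acetate | COC(=O)COCc1ccccc1
A6 | alternative 3 | 5,6,7-tris(benzyloxy)-2-[4-(benzyloxy)phenyl]-4H-chromen-4-one (identical with 10) | O=c1cc(-c2ccc(OCc3ccccc3)cc2)oc2cc(OCc3ccccc3)c(OCc3ccccc3)c(OCc3ccccc3)c12
A7 | alternative 3 | 2-iodo-3,4,5-tris(benzyloxy)phenol | Oc1cc(OCc2ccccc2)c(OCc2ccccc2)c(OCc2ccccc2)c1I
A8 | alternative 3 | 1-(benzyloxy)-4-ethynylbenzene | C#Cc1ccc(OCc2ccccc2)cc1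
A9 | alternative 3 | carbon monoxide | [C-]#[O+]
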